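Start with the easy step: cedar repeats the north-west run, same charge, same closed flask, read at its last line.

| flask | substrate | remark | time |
|---|---|---|---|
| north-west | 0.050 M | run made earlier |  |
| east | 0.070 M | run made earlier |  |
| north | 0.11 M | run made earlier |  |
| birch | 0.050 M | one stirred flow tank at steady state, fed with the mixture as stated, mean residence time 3.0 h |  |
| cedar | 0.050 M | everything together in a closed stirred flask, run for 3.0 h | 3.0 h |

north-west run (percent of the substrate charged)

| time / h | single ring / % | open dimer / % | open trimer / % |
|---|---|---|---|
| 0.167 | 20.0 | 0 | 0.9 |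
| 0.500 | 29.2 | 2.1 | 3.9 |
| 0.833 | 30.7 | 0.7 | 2.4 |
| 1.33 | 29.7 | 0.9 | 3.2 |
| 2.00 | 25.9 | 0 | 4.2 |
| 2.50 | 25.7 | 0 | 3.9 |
| 3.00 | 25.5 | 0.1 | 3.9 |

east run (percent of the substrate charged)

| time / min | single ring / % | open dimer / % | open trimer / % |
|---|---|---|---|
| 6.00 | 12.0 | 2.8 | 2.4 |
| 15.0 | 24.4 | 0.9 | 1.9 |
| 30.0 | 28.9 | 2.3 | 3.3 |
| 50.0 | 28.2 | 0 | 4.2 |
| 60.0 | 30.0 | 0.6 | 2.6 |
| 80.0 | 26.1 | 0.8 | 4.8 |
| 120 | 24.1 | 0.3 | 6.2 |

north run (percent of the substrate charged)

| time / min | single ring / % | open dimer / % | open trimer / % |
|---|---|---|---|
| 6.00 | 12.5 | 2.9 | 1.6 |
| 15.0 | 22.6 | 2.3 | 4.7 |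
| 30.0 | 26.8 | 0 | 5.1 |
| 50.0 | 26.6 | 0 | 8.1 |
| 60.0 | 26.5 | 0.5 | 7.9 |
| 80.0 | 24.0 | 1.0 | 9.3 |
| 120 | 22.2 | 1.4 | 11.0 |

(each reading ± 1 percentage point)

- in percentages every species weighs as the substrate in it: one open dimer or ring dimer counts as two
- in percentages every species weighs as the substrate in it: one open trimer counts as three
- the stated concentrations are those of everything mixed, before any reaction; amounts are the same in each set-up
- the numbers in the tables scatter with a standard deviation of 1 percentage point
- steps under discussion: open dimer -> ring dimer; single ring <-> isomer of the product; 2 substrate -> open dimer; substrate <-> single ring; substrate + open dimer -> open trimer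
- the earlier runs were made in a closed, stirred flask

1. the set-up with the highest share of single ring in all that became single ring or open dimer or open trimer or ring dimer or isomer of the product, at the outlet or at the end ("none" if the first two lie within 2 percentage points) (birch / cedar / none)
2. share of single ring in all that became single ring or open dimer or open trimer or ring dimer or isomer of the product, at the outlet or at the end, birch
3. share of single ring in all that became single ring or open dimer or open trimer or ring dimer or isomer of the product, at the outlet or at the end, cedar

Write the asked share as y = P/C, with P the single ring and C the percent of the charge no longer substrate. Now take birch, a stirred tank with mean residence time τ, and reckon its age from τ before anything else: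

t_m = τ · ln(two) = 3.0 h · 0.693 = 2.08 h

Call t_m the median age of the outlet. By the exponential residence-time distribution of an ideal tank, half of what leaves birch is younger than t_m.

So hold birch against the north-west run near t_m, and cedar against its end. Single ring reads 25.9% at 2.00 h and 25.5% at 3.00 h, with a scatter of 1 percentage point. That gap of 0.4 points says little about how P moves there. The median age t_m lies below the time of cedar, though the mean age of the birch outlet equals τ; on this reckoning I expect a smaller C in birch and commit to birch.

The forecast says otherwise: none, with 59% for birch and 57% for cedar, and it judges “Isomerisation looks minor”.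

The simulation gives birch: 41.3% at the birch outlet, 33.4% at the end of cedar.

    open dimer → ring dimer (k = 0.130 min⁻¹)
    single ring ⇌ isomer of the product (K = 1.60, k = 0.0150 min⁻¹)
    2 substrate → open dimer (k = 0.0320 M⁻¹ min⁻¹)
    substrate ⇌ single ring (K = 0.810, k = 0.0270 min⁻¹)
    substrate + open dimer → open trimer (k = 1.50 M⁻¹ min⁻¹)

Less of the charge has reacted in birch, 59.5% against 70.4% in cedar, with single ring 24.6% against 23.5%. Take the back-mixing out of birch and its share drops to 33.4%: back-mixing is part of what lifts it. Take away the path from single ring to isomer of the product, both ways, and the gap between birch and cedar shrinks from 7.9 points to 2 points: that path is the largest single effect on the gap, not the main reason. Use t_m again on the flask of cedar left until 2.0 h, close to 2.08 h: it holds single ring 25.5% and substrate 33.9%, and its share is 38.6%, beside 41.3% at the birch outlet.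

The numbers in the tables are simulated for an exercise; noise was put on by code.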